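Atoms are numbered as in ent-kaurane. Everything rests on closing ring D (C8, C14, C13, C16, C15) of the bicyclo[3.2.1]octenone last, by joining C15 to C16. A chromium/nickel-mediated reductive alkyne–aldehyde coupling does this in one operation. It exploits the cis-1,3 relationship of the C13 ethynyl and C8 formyl groups on the ring C cyclohexenone and the chelating C9 ketone, and it forms the bicycle, the C16=C17 methylene and the C15 carbinol together. The precursor, a 4-ethynyl-6-formylcyclohex-2-enone carrying the ring A lactone on C7, arises from a catalyst-controlled Diels–Alder reaction of a 1-silyloxydienyne with a lactone-substituted 2-methylene aldehyde.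

Key step: step 15

Assumption: the sense of induction in steps 3 and 13 is taken from the accepted transition-state models for proline and oxazaborolidinium catalysis, recalled and not re-checked against a model reaction; the enantiomeric catalyst is used if the sense proves opposite.

Step 1
Reactants: 1 dimethyl 2-allylmalonate; 2 5-bromo-2-methylpent-1-ene
Product: 3 dimethyl 2-allyl-2-(4-methylpent-4-en-1-yl)malonate
Conditions: NaH, DMF, 0 → 50 °C
Reagents that add atoms: none
Why: SN2 C-alkylation of the sodium malonate by an unhindered primary bromide should give the quaternary diester; no stereocenter is formed.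

Step 2
Reactants: 3 dimethyl 2-allyl-2-(4-methylpent-4-en-1-yl)malonate
Product: 4 dimethyl 2-(2-oxoethyl)-2-(4-oxopentyl)malonate
Conditions: O3, CH2Cl2, −78 °C; PPh3, −78 °C → rt
Reagents that add atoms: ozone [O-][O+]=O
Why: Double ozonolysis with reductive work-up should turn the monosubstituted alkene into the aldehyde and the 1,1-disubstituted alkene into the methyl ketone.

Step 3
Reactants: 4 dimethyl 2-(2-oxoethyl)-2-(4-oxopentyl)malonate
Product: 5 dimethyl (2R,3R)-2-formyl-3-hydroxy-3-methylcyclohexane-1,1-dicarboxylate (formyl trans to hydroxyl)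
Conditions: (R)-proline (30 mol%), DMSO, rt
Reagents that add atoms: none
Why: Proline-catalysed 6-enolexo aldolization, in which the faster-formed aldehyde enamine should attack the methyl ketone through the Houk–List transition state, the carboxylic acid delivering the ketone to one enamine face (sets C5) with hydroxyl anti to formyl (sets C10).

Step 4
Reactants: 5 dimethyl (2R,3R)-2-formyl-3-hydroxy-3-methylcyclohexane-1,1-dicarboxylate; 6 but-3-en-1-ylmagnesium bromide
Product: 7 dimethyl (2S,3R)-3-hydroxy-2-(1-hydroxypent-4-en-1-yl)-3-methylcyclohexane-1,1-dicarboxylate (both carbinol epimers)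
Conditions: 6 (2.3 equiv), THF, −78 °C; AcOH, −78 °C
Reagents that add atoms: none
Why: Grignard 1,2-addition to the aldehyde should outrun attack on the hindered malonate esters at −78 °C; the new carbinol configuration is immaterial because step 5 removes it, and the cold acidic quench is meant to prevent premature lactonization.

Step 5
Reactants: 7 dimethyl (2S,3R)-3-hydroxy-2-(1-hydroxypent-4-en-1-yl)-3-methylcyclohexane-1,1-dicarboxylate
Product: 8 dimethyl (2R,3R)-3-hydroxy-3-methyl-2-(pent-4-enoyl)cyclohexane-1,1-dicarboxylate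
Conditions: Dess–Martin periodinane, NaHCO3, CH2Cl2, 0 °C
Reagents that add atoms: none
Why: Dess–Martin oxidation should convert only the secondary alcohol, and the buffered neutral medium avoids retro-aldol cleavage of the β-hydroxy ketone.

Step 6
Reactants: 8 dimethyl (2R,3R)-3-hydroxy-3-methyl-2-(pent-4-enoyl)cyclohexane-1,1-dicarboxylate
Product: 10 methyl (3R,3aS,4R,7aR)-3-(but-3-en-1-yl)-4-hydroxy-4-methyl-1-oxohexahydroisobenzofuran-7a(1H)-carboxylate, via diol diester 9 (not isolated)
Conditions: Zn(BH4)2, Et2O, −30 °C; aq. NH4Cl; then PPTS (cat.), PhMe, 50 °C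
Reagents that add atoms: none
Why: Chelation-controlled reduction of a β-hydroxy ketone, in which the zinc alkoxide of the tertiary hydroxyl binds the ketone and hydride should enter the chelate opposite the axial C10 methyl (sets C6), followed by acid-catalysed lactonization onto the ester cis to the new hydroxyl.

Step 7
Reactants: 10 methyl (3R,3aS,4R,7aR)-3-(but-3-en-1-yl)-4-hydroxy-4-methyl-1-oxohexahydroisobenzofuran-7a(1H)-carboxylate
Product: 11 (3R,3aS,4R)-3-(but-3-en-1-yl)-4-hydroxy-4-methylhexahydroisobenzofuran-1(3H)-one (both C7a epimers)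
Conditions: LiCl, H2O, DMSO, 150 °C
Reagents that add atoms: none
Why: Krapcho dealkoxycarbonylation (chloride demethylates the malonate-type ester, the carboxylate loses CO2) should leave the lactone intact; the C7a epimers converge in step 8.

Step 8
Reactants: 11 (3R,3aS,4R)-3-(but-3-en-1-yl)-4-hydroxy-4-methylhexahydroisobenzofuran-1(3H)-one
Product: 12 (3R,3aS,4R,7aR)-3-(but-3-en-1-yl)-4-hydroxy-4,7a-dimethylhexahydroisobenzofuran-1(3H)-one
Conditions: LDA (2.3 equiv), THF, −78 °C; MeI, −78 → −20 °C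
Reagents that add atoms: iodomethane CI
Why: Alkylation of the ring-fusion lactone enolate (formed as the dianion with the tertiary alkoxide) should occur on the convex face, syn to H5 and anti to the C5–C10 bond, giving the cis-fused lactone with the C4 methyl set.

Step 9
Reactants: 12 (3R,3aS,4R,7aR)-3-(but-3-en-1-yl)-4-hydroxy-4,7a-dimethylhexahydroisobenzofuran-1(3H)-one
Product: 13 (3R,3aS,4R,7aR)-4-hydroxy-4,7a-dimethyl-3-(3-oxopropyl)hexahydroisobenzofuran-1(3H)-one
Conditions: O3, CH2Cl2, −78 °C; PPh3, −78 °C → rt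
Reagents that add atoms: ozone [O-][O+]=O
Why: Ozonolysis of the terminal alkene with reductive work-up should unmask the aldehyde without touching lactone or tertiary alcohol.

Step 10
Reactants: 13 (3R,3aS,4R,7aR)-4-hydroxy-4,7a-dimethyl-3-(3-oxopropyl)hexahydroisobenzofuran-1(3H)-one
Product: 14 (3R,3aS,4R,7aR)-3-(2-formylprop-2-en-1-yl)-4-hydroxy-4,7a-dimethylhexahydroisobenzofuran-1(3H)-one
Conditions: 37% aq. HCHO, pyrrolidine (10 mol%), EtCO2H (10 mol%), i-PrOH, 45 °C
Reagents that add atoms: formaldehyde C=O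
Why: Organocatalytic α-methylenation (Mannich condensation of the aldehyde enamine with formaldehyde, then elimination) should give the 2-substituted acrolein.

Step 11
Reactants: 15 potassium (1E,3E)-5-oxopenta-1,3-dien-1-olate (glutaconaldehyde potassium salt)
Product: 16 (2E,4E)-5-(triisopropylsilyloxy)penta-2,4-dienal
Conditions: TIPSCl, DMF, 0 °C
Reagents that add atoms: chlorotriisopropylsilane CC(C)[Si](Cl)(C(C)C)C(C)C
Why: O-silylation of the all-trans glutaconaldehyde enolate by the hard silyl chloride should keep both E double bonds.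

Step 12
Reactants: 16 (2E,4E)-5-(triisopropylsilyloxy)penta-2,4-dienal
Product: 17 [(1E,3E)-hexa-1,3-dien-5-yn-1-yloxy]triisopropylsilane
Conditions: TMSCHN2, n-BuLi, THF, −78 °C → rt
Reagents that add atoms: trimethylsilyldiazomethane C[Si](C)(C)C=[N+]=[N-]
Why: Colvin homologation (addition of lithiated trimethylsilyldiazomethane, Peterson elimination, 1,2-hydride shift of the alkylidene carbene) should give the terminal alkyne under aprotic conditions that spare the silyl dienol ether.

Step 13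
Reactants: 14 (3R,3aS,4R,7aR)-3-(2-formylprop-2-en-1-yl)-4-hydroxy-4,7a-dimethylhexahydroisobenzofuran-1(3H)-one; 17 [(1E,3E)-hexa-1,3-dien-5-yn-1-yloxy]triisopropylsilane
Product: 19 (1S,2S,5S)-5-ethynyl-2-hydroxy-1-{[(1R,3aR,7R,7aS)-7-hydroxy-3a,7-dimethyl-3-oxooctahydroisobenzofuran-1-yl]methyl}cyclohex-3-ene-1-carbaldehyde, via silyl ether adduct 18 (not isolated)
Conditions: (R)-3,3-diphenyl-1-(2-methylphenyl)tetrahydro-1H,3H-pyrrolo[1,2-c][1,3,2]oxazaborole (20 mol%), Tf2NH (18 mol%), CH2Cl2, −78 → −40 °C; then HF·pyridine, THF, 0 °C → rt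
Reagents that add atoms: none
Why: Oxazaborolidinium-catalysed Diels–Alder reaction of a 1-silyloxydiene with a 2-substituted acrolein, which should give the ortho adduct with formyl endo (formyl cis to both the siloxy and the ethynyl group), the catalyst-bound s-trans enal exposing one face so that C8 (and with it C13 and C9) is set by the catalyst and not by the remote lactone, before fluoride cleaves the silyl ether.

Step 14
Reactants: 19 (1S,2S,5S)-5-ethynyl-2-hydroxy-1-{[(1R,3aR,7R,7aS)-7-hydroxy-3a,7-dimethyl-3-oxooctahydroisobenzofuran-1-yl]methyl}cyclohex-3-ene-1-carbaldehyde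
Product: 20 (1R,5S)-5-ethynyl-1-{[(1R,3aR,7R,7aS)-7-hydroxy-3a,7-dimethyl-3-oxooctahydroisobenzofuran-1-yl]methyl}-2-oxocyclohex-3-ene-1-carbaldehyde
Conditions: Dess–Martin periodinane, NaHCO3, CH2Cl2, 0 °C → rt
Reagents that add atoms: none
Why: Dess–Martin oxidation of the allylic alcohol should give the enone, the non-enolisable formyl group and the tertiary alcohol being inert.

Step 15
Reactants: 20 (1R,5S)-5-ethynyl-1-{[(1R,3aR,7R,7aS)-7-hydroxy-3a,7-dimethyl-3-oxooctahydroisobenzofuran-1-yl]methyl}-2-oxocyclohex-3-ene-1-carbaldehyde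
Product: 21 (3R,3aS,4R,7aR)-4-hydroxy-3-{[(1R,5S,7R)-7-hydroxy-6-methylidene-2-oxobicyclo[3.2.1]oct-3-en-1-yl]methyl}-4,7a-dimethylhexahydroisobenzofuran-1(3H)-one
Conditions: CrCl2 (4 equiv), NiCl2 (10 mol%), PPh3 (20 mol%), H2O (2 equiv), DMF, 25 °C
Reagents that add atoms: none
Why: Zerovalent nickel, generated from NiCl2 by CrCl2, should add H–Ni across the terminal alkyne in the Markovnikov sense (water is the hydrogen source); the C16 alkenylnickel transmetalates to trivalent chromium and the alkenylchromium adds to the C15 aldehyde. The closest known reaction is the chromium/nickel-mediated reductive coupling of terminal alkynes with aldehydes to 2-substituted allylic alcohols, an alkyne-based variant of the Nozaki–Hiyama–Kishi reaction, used here intramolecularly. Ring D closes by a 5-exo-trig addition to the formyl group, which completes the bicyclo[3.2.1]octenone because ethynyl and formyl are cis-1,3 on ring C. C15 is the only new stereocenter: trivalent chromium bridging the C9 ketone and C15 aldehyde oxygens should hold the formyl C=O syn to the C8–C9 bond, so the carbinol oxygen ends on the face of the enone bridge, as the target requires. The step needs chemoselectivity for the aldehyde over enone, ketone and lactone, which the aldehyde preference of alkenylchromium reagents secures, and metalation at the internal alkyne carbon, which hydronickelation of a terminal alkyne secures. The tertiary hydroxyl needs no protection under these nearly neutral conditions.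

Step 16
Reactants: 21 (3R,3aS,4R,7aR)-4-hydroxy-3-{[(1R,5S,7R)-7-hydroxy-6-methylidene-2-oxobicyclo[3.2.1]oct-3-en-1-yl]methyl}-4,7a-dimethylhexahydroisobenzofuran-1(3H)-one
Product: 22 (1R,5S,7R)-1-{[(1R,3aR,7R,7aS)-7-hydroxy-3a,7-dimethyl-3-oxooctahydroisobenzofuran-1-yl]methyl}-6-methylidene-2-oxobicyclo[3.2.1]oct-3-en-7-yl acetate (CNP0172716.1)
Conditions: Ac2O, pyridine, DMAP (cat.), CH2Cl2, 0 °C
Reagents that add atoms: acetic anhydride CC(=O)OC(C)=O
Why: Acylation of the secondary allylic alcohol should be selective, since the hindered tertiary alcohol does not acetylate at 0 °C.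

Compound list
1 | dimethyl 2-allylmalonate | C=CCC(C(=O)OC)C(=O)OC | starting material
2 | 5-bromo-2-methylpent-1-ene | C=C(C)CCCBr | starting material
3 | dimethyl 2-allyl-2-(4-methylpent-4-en-1-yl)malonate | C=CCC(CCCC(C)=C)(C(=O)OC)C(=O)OC | intermediate
4 | dimethyl 2-(2-oxoethyl)-2-(4-oxopentyl)malonate | O=CCC(CCCC(C)=O)(C(=O)OC)C(=O)OC | intermediate
5 | dimethyl (2R,3R)-2-formyl-3-hydroxy-3-methylcyclohexane-1,1-dicarboxylate | O=C[C@H]1[C@](C)(O)CCCC1(C(=O)OC)C(=O)OC | intermediate
6 | but-3-en-1-ylmagnesium bromide | C=CCC[Mg]Br | starting material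
7 | dimethyl (2S,3R)-3-hydroxy-2-(1-hydroxypent-4-en-1-yl)-3-methylcyclohexane-1,1-dicarboxylate, both carbinol epimers | OC(CCC=C)[C@H]1[C@](C)(O)CCCC1(C(=O)OC)C(=O)OC | intermediate
8 | dimethyl (2R,3R)-3-hydroxy-3-methyl-2-(pent-4-enoyl)cyclohexane-1,1-dicarboxylate | C=CCCC(=O)[C@H]1[C@](C)(O)CCCC1(C(=O)OC)C(=O)OC | intermediate
9 | dimethyl (2S,3R)-3-hydroxy-2-[(1R)-1-hydroxypent-4-en-1-yl]-3-methylcyclohexane-1,1-dicarboxylate | C=CCC[C@@H](O)[C@H]1[C@](C)(O)CCCC1(C(=O)OC)C(=O)OC | intermediate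
10 | methyl (3R,3aS,4R,7aR)-3-(but-3-en-1-yl)-4-hydroxy-4-methyl-1-oxohexahydroisobenzofuran-7a(1H)-carboxylate | C=CCC[C@H]1OC(=O)[C@]2(C(=O)OC)CCC[C@@](C)(O)[C@H]12 | intermediate
11 | (3R,3aS,4R)-3-(but-3-en-1-yl)-4-hydroxy-4-methylhexahydroisobenzofuran-1(3H)-one, both C7a epimers | C=CCC[C@H]1OC(=O)C2CCC[C@@](C)(O)[C@H]12 | intermediate
12 | (3R,3aS,4R,7aR)-3-(but-3-en-1-yl)-4-hydroxy-4,7a-dimethylhexahydroisobenzofuran-1(3H)-one | C=CCC[C@H]1OC(=O)[C@]2(C)CCC[C@@](C)(O)[C@H]12 | intermediate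
13 | (3R,3aS,4R,7aR)-4-hydroxy-4,7a-dimethyl-3-(3-oxopropyl)hexahydroisobenzofuran-1(3H)-one | O=CCC[C@H]1OC(=O)[C@]2(C)CCC[C@@](C)(O)[C@H]12 | intermediate
14 | (3R,3aS,4R,7aR)-3-(2-formylprop-2-en-1-yl)-4-hydroxy-4,7a-dimethylhexahydroisobenzofuran-1(3H)-one | C=C(C=O)C[C@H]1OC(=O)[C@]2(C)CCC[C@@](C)(O)[C@H]12 | intermediate
15 | potassium (1E,3E)-5-oxopenta-1,3-dien-1-olate | [K+].[O-]/C=C/C=C/C=O | starting material
16 | (2E,4E)-5-(triisopropylsilyloxy)penta-2,4-dienal | O=C/C=C/C=C/O[Si](C(C)C)(C(C)C)C(C)C | intermediate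
17 | [(1E,3E)-hexa-1,3-dien-5-yn-1-yloxy]triisopropylsilane | C#C/C=C/C=C/O[Si](C(C)C)(C(C)C)C(C)C | intermediate
18 | (1S,2S,5S)-5-ethynyl-1-{[(1R,3aR,7R,7aS)-7-hydroxy-3a,7-dimethyl-3-oxooctahydroisobenzofuran-1-yl]methyl}-2-(triisopropylsilyloxy)cyclohex-3-ene-1-carbaldehyde | C#C[C@@H]1C=C[C@H](O[Si](C(C)C)(C(C)C)C(C)C)[C@@](C[C@H]2OC(=O)[C@]3(C)CCC[C@@](C)(O)[C@H]23)(C1)C=O | intermediate
19 | (1S,2S,5S)-5-ethynyl-2-hydroxy-1-{[(1R,3aR,7R,7aS)-7-hydroxy-3a,7-dimethyl-3-oxooctahydroisobenzofuran-1-yl]methyl}cyclohex-3-ene-1-carbaldehyde | C#C[C@@H]1C=C[C@H](O)[C@@](C[C@H]2OC(=O)[C@]3(C)CCC[C@@](C)(O)[C@H]23)(C1)C=O | intermediate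
20 | (1R,5S)-5-ethynyl-1-{[(1R,3aR,7R,7aS)-7-hydroxy-3a,7-dimethyl-3-oxooctahydroisobenzofuran-1-yl]methyl}-2-oxocyclohex-3-ene-1-carbaldehyde | C#C[C@@H]1C=CC(=O)[C@@](C[C@H]2OC(=O)[C@]3(C)CCC[C@@](C)(O)[C@H]23)(C1)C=O | intermediate
21 | (3R,3aS,4R,7aR)-4-hydroxy-3-{[(1R,5S,7R)-7-hydroxy-6-methylidene-2-oxobicyclo[3.2.1]oct-3-en-1-yl]methyl}-4,7a-dimethylhexahydroisobenzofuran-1(3H)-one | C=C1[C@@H]2C=CC(=O)[C@@](C[C@H]3OC(=O)[C@]4(C)CCC[C@@](C)(O)[C@H]34)(C2)[C@@H]1O | intermediate
22 | (1R,5S,7R)-1-{[(1R,3aR,7R,7aS)-7-hydroxy-3a,7-dimethyl-3-oxooctahydroisobenzofuran-1-yl]methyl}-6-methylidene-2-oxobicyclo[3.2.1]oct-3-en-7-yl acetate | C=C1[C@@H]2C=CC(=O)[C@@](C[C@H]3OC(=O)[C@]4(C)CCC[C@@](C)(O)[C@H]34)(C2)[C@@H]1OC(C)=O | target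

Total step count: 16. Longest linear sequence: 14 steps (steps 1–10 and 13–16; steps 11–12 make the diene separately).

Steps most likely to fail

1. Step 15. Hydronickelation of the alkyne may be slow or unselective, or the low-valent metals may reduce the enone or oligomerise the alkyne before the ring closes. The fallback is the classical Nozaki–Hiyama–Kishi closure with a preformed alkenyl triflate; it sets out from dienal 16 and enal 14 and comes back at 21. MeMgBr adds to 16 to give the dienol F1, MnO2 oxidises it to the dienone F2, and KHMDS/PhNTf2 gives the trienyl triflate F3. Diels–Alder reaction of F3 with 14 under the conditions of step 13 gives the silyl ether adduct F4 and, after HF·pyridine, the alcohol F5. Dess–Martin oxidation gives the keto aldehyde F6, and CrCl2 with catalytic NiCl2 in DMF should close ring D to 21 under the same chelation control.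

2. Step 3. Enamine formation at the methyl ketone with aldol attack on the aldehyde (reversed donor and acceptor roles) may compete, and attack of the hindered enamine may be slow. The fallback makes the same C5–C10 bond by epoxide opening, which has no such ambiguity; it sets out from 1 and comes back at 5. Hydroboration of 1 with 9-BBN and B-alkyl Suzuki coupling with (E)-3-iodobut-2-en-1-ol (PdCl2(dppf), K3PO4) gives the allylic alcohol F7. Sharpless epoxidation (Ti(OiPr)4, D-(−)-diethyl tartrate, t-BuOOH) gives the epoxy alcohol F8, which is silylated (TBSCl, imidazole) to F9. NaH in THF should close the ring by 6-endo attack of the malonate at the less substituted epoxide carbon with inversion, giving the cyclohexanol F10. HF·pyridine gives the diol F11, and immediate Dess–Martin oxidation of its primary alcohol gives 5.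

3. Step 13. Endo or facial selectivity may be poor, or the free tertiary hydroxyl and the lactone may inhibit the boron catalyst. The fallback moves the stereocontrol to a chiral diene; it sets out from 17 and 14 and comes back at 19. Desilylation of 17 with TBAF and O-acylation of the dienolate with (R)-O-methylmandeloyl chloride gives the dienyl ester F12 (its enantiomer is used if the shielded diene face proves to be the other one). Diels–Alder reaction with 14 promoted by BF3·OEt2 in CH2Cl2 at −78 °C gives the adduct F13, and K2CO3 in MeOH at 0 °C removes the auxiliary to give 19.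

Further compounds
F1 | step 15 | (3E,5E)-6-(triisopropylsilyloxy)hexa-3,5-dien-2-ol | CC(O)/C=C/C=C/O[Si](C(C)C)(C(C)C)C(C)C
F2 | step 15 | (3E,5E)-6-(triisopropylsilyloxy)hexa-3,5-dien-2-one | CC(=O)/C=C/C=C/O[Si](C(C)C)(C(C)C)C(C)C
F3 | step 15 | (3E,5E)-6-(triisopropylsilyloxy)hexa-1,3,5-trien-2-yl trifluoromethanesulfonate | C=C(OS(=O)(=O)C(F)(F)F)/C=C/C=C/O[Si](C(C)C)(C(C)C)C(C)C
F4 | step 15 | 1-[(1S,4S,5S)-5-formyl-5-{[(1R,3aR,7R,7aS)-7-hydroxy-3a,7-dimethyl-3-oxooctahydroisobenzofuran-1-yl]methyl}-4-(triisopropylsilyloxy)cyclohex-2-en-1-yl]ethenyl trifluoromethanesulfonate | C=C(OS(=O)(=O)C(F)(F)F)[C@@H]1C=C[C@H](O[Si](C(C)C)(C(C)C)C(C)C)[C@@](C[C@H]2OC(=O)[C@]3(C)CCC[C@@](C)(O)[C@H]23)(C1)C=O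
F5 | step 15 | 1-[(1S,4S,5S)-5-formyl-4-hydroxy-5-{[(1R,3aR,7R,7aS)-7-hydroxy-3a,7-dimethyl-3-oxooctahydroisobenzofuran-1-yl]methyl}cyclohex-2-en-1-yl]ethenyl trifluoromethanesulfonate | C=C(OS(=O)(=O)C(F)(F)F)[C@@H]1C=C[C@H](O)[C@@](C[C@H]2OC(=O)[C@]3(C)CCC[C@@](C)(O)[C@H]23)(C1)C=O
F6 | step 15 | 1-[(1S,5R)-5-formyl-5-{[(1R,3aR,7R,7aS)-7-hydroxy-3a,7-dimethyl-3-oxooctahydroisobenzofuran-1-yl]methyl}-4-oxocyclohex-2-en-1-yl]ethenyl trifluoromethanesulfonate | C=C(OS(=O)(=O)C(F)(F)F)[C@@H]1C=CC(=O)[C@@](C[C@H]2OC(=O)[C@]3(C)CCC[C@@](C)(O)[C@H]23)(C1)C=O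
F7 | step 3 | dimethyl 2-[(4E)-6-hydroxy-4-methylhex-4-en-1-yl]malonate | OC/C=C(\C)CCCC(C(=O)OC)C(=O)OC
F8 | step 3 | dimethyl 2-{3-[(2R,3R)-3-(hydroxymethyl)-2-methyloxiran-2-yl]propyl}malonate | OC[C@H]1O[C@]1(C)CCCC(C(=O)OC)C(=O)OC
F9 | step 3 | dimethyl 2-{3-[(2R,3R)-3-[(tert-butyldimethylsilyloxy)methyl]-2-methyloxiran-2-yl]propyl}malonate | CC(C)(C)[Si](C)(C)OC[C@H]1O[C@]1(C)CCCC(C(=O)OC)C(=O)OC
F10 | step 3 | dimethyl (2S,3R)-2-[(tert-butyldimethylsilyloxy)methyl]-3-hydroxy-3-methylcyclohexane-1,1-dicarboxylate | CC(C)(C)[Si](C)(C)OC[C@H]1[C@](C)(O)CCCC1(C(=O)OC)C(=O)OC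
F11 | step 3 | dimethyl (2S,3R)-3-hydroxy-2-(hydroxymethyl)-3-methylcyclohexane-1,1-dicarboxylate | OC[C@H]1[C@](C)(O)CCCC1(C(=O)OC)C(=O)OC
F12 | step 13 | (1E,3E)-hexa-1,3-dien-5-yn-1-yl (2R)-2-methoxy-2-phenylacetate | C#C/C=C/C=C/OC(=O)[C@H](OC)c1ccccc1
F13 | step 13 | (1S,4S,6S)-4-ethynyl-6-formyl-6-{[(1R,3aR,7R,7aS)-7-hydroxy-3a,7-dimethyl-3-oxooctahydroisobenzofuran-1-yl]methyl}cyclohex-2-en-1-yl (2R)-2-methoxy-2-phenylacetate | C#C[C@@H]1C=C[C@H](OC(=O)[C@H](OC)c2ccccc2)[C@@](C[C@H]3OC(=O)[C@]4(C)CCC[C@@](C)(O)[C@H]34)(C1)C=O
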